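## The problem

Target 16 is a furofuran lignan of configuration (7R,8S,7'R,8'S). Two tetrahydrofuran rings, ring A (O1, C7, C8, C8', C9') and ring B (O2, C7', C8', C8, C9), share the C8–C8' bond in a cis fusion, and each benzylic carbon (C7, C7') carries its aryl group on the convex face. The four stereocentres are contiguous and depend on one another. The ring fusion forces C8 and C8' to be cis, and a benzylic centre, once fixed, can direct its neighbour (trans) and, through the bicycle, the far benzylic carbon (exo). One controlled centre can therefore be enough. The bicyclic core is C2-symmetric and the two guaiacyl rings differ only at the para oxygen (free phenol on the C7 aryl, prenyl ether on the C7' aryl). A synthesis must therefore join two different aryl-C3 halves or accept a statistical desymmetrisation. Both benzylic C–O bonds are activated by a para oxygen and ionise under protic or Lewis acid, which epimerises C7 and C7'. The prenyl ether is acid-labile, and its trisubstituted alkene does not survive hydrogenation, carbenoids or strong electrophiles, so the phenol needs a mask that leaves without acid or hydrogen. The only C–C bond between the two aryl-C3 halves is C8–C8'. C8 carries the C9 oxygen as neighbour and is linked to the C8'=C7' position by the chain C8–C7–O1–C9'–C8'. A radical at C8, released from a C8–C9 epoxide, can therefore add 5-exo to a C8'=C7' styrene across the O1 ether. The C9 oxygen freed by the same epoxide opening is then placed to capture C7'.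

## Retrosynthesis

**16 from 15.** Only the O–Si bond of the phenol is cut. A silyl ether is chosen because fluoride removes it without acid or hydrogen, so the benzylic ethers, the prenyl ether and the four stereocentres are not at risk. Benzyl or acetal protection would need hydrogenolysis or acid at the last step. The forward reaction only has to be non-acidic.

**15 from 12.** The C8–C8' bond and the C7'–O2 bond are cut together. Cutting at the aryl–carbon bonds would leave a preformed ring with two or more stereocentres to be made separately. The chosen cut removes both rings and three stereocentres at once and leaves the acyclic epoxy cinnamyl ether 12 with one relevant stereocentre, C7 (the epoxide centre C8 is erased in the radical). The forward reaction must open the epoxide toward C8 with trivalent titanium and close ring A 5-exo with C8 trans to the C7 aryl and cis to C8' (titanium intermediate 13). It must then oxidise C7' with iodine (iodide 14), close ring B with the aryl exo, and leave the prenyl alkene and the silyl ether alone. The aryl groups are assigned on purpose. The less donating silyloxy aryl sits on the preset centre C7, which must not ionise, and the better donor (prenyloxy aryl) sits on C7', which must be oxidised. Because the core is C2-symmetric, the opposite assignment would lead to the same compound 15.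

**12 from 5 and 11.** The O1–C9' ether bond is cut. Forming O1–C7 instead would need substitution at the electron-rich benzylic carbon and would scramble C7. The precursors are epoxy alcohol 5 and cinnamyl bromide 11, each a vanillin-derived aryl-C3 unit. The forward etherification must avoid a free alkoxide, because that would cause epoxide migration in 5 or silyl transfer, and it must give the linear E ether.

**5 from 4, 2, 3 and 1.** The epoxide oxygen is removed to give racemic aryl vinyl carbinol 4, which comes from aldehyde 2 and vinylmagnesium bromide 3 (C7–C8 bond), and 2 from vanillin 1. A titanium–tartrate epoxidation with kinetic resolution both selects the C7 enantiomer and installs the epoxide in one step. This is shorter than an asymmetric vinyl addition followed by a separate epoxidation. It asks for a sufficient rate difference between the enantiomers of 4 and a stop below half conversion, and at most half of 4 can be used.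

**11 from 10, 9, 7, 8, 6 and 1.** The C–Br bond goes back to alcohol 10 and the allylic alcohol to ester 9. The C=C bond of 9 comes from O-prenyl vanillin 7 and phosphonate 8, and 7 from 1 and prenyl bromide 6. These are routine operations. The only demand is a neutral bromination, since the prenyl ether and the electron-rich cinnamyl system do not tolerate HBr.

## Roads not taken

**Alternative 1:** The cut is at C7'–C8' and C7–C8, so both aryl-bearing carbons are attached to a four-carbon C9'–C8'–C8–C9 unit. In the forward step the lithium derivative of the prenyloxy aryl dithiane A3 adds to C8' of the menthyloxy butenolide A2 anti to the menthyloxy group. The lactone enolate is then trapped by aldehyde 2 anti to the new substituent, giving the trans-disubstituted lactone A1 as a mixture of C7 carbinol epimers.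
- Merits: three components and both ring-fusion centres are joined in one flask. The absolute configuration comes from a recoverable auxiliary, so no material is discarded in a resolution, and the two aryl groups are different from the start.
- Weak points for 16: no ring of the target is closed. The thioacetal at C7' must be removed with mercury salts or oxidants that also attack the prenyl alkene. C7' must be reduced and the lactone and acetal carbons reduced to alcohols. Both rings are then closed by acid-mediated dehydration at the two benzylic carbons, which exposes the prenyl ether to acid and leaves C7 and C7' to thermodynamic control with only a small exo preference.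
- Comparison: A1 is reached more convergently and with better material economy than 12, and its C8/C8' control is more secure than a radical closure. Against this, the chosen plan closes both rings in the bond-forming step and needs three steps from fragment union to 16 instead of roughly twice as many. It also never unmasks a thioacetal or runs an acidic cyclisation next to the prenyl group.

**Alternative 2:** Both aryl–carbon bonds (at C7 and C7') are cut and the bicyclic core is made first. In the forward step Me3SiBr ionises each anomeric acetate of the bis-lactol diacetate A5 to a cyclic oxocarbenium ion, and the arylzinc reagent A6 adds to C7 and C7' from the convex face, giving the bis-silyl ether A4.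
- Merits: this is the most convergent entry to the ring system, and only C8 and C8' must be controlled beforehand. Convex-face attack on a rigid cis-fused oxocarbenium ion should be more exo-selective than a radical closure, and the aryl groups can be varied last.
- Weak points for 16: A4 is C2-symmetric with the same aryl group twice, so the difference between the phenols must be created afterwards. One way is full desilylation to diphenol A7 and mono-prenylation, which is statistical. The other is two successive additions of different arylzinc reagents, which is also statistical at the first addition because the two acetates are homotopic. Enantiopure A5 needs a route of its own.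
- Comparison: for a symmetrical furofuran this road would be preferable, and its control at the benzylic carbons is better. The chosen plan sets against it that the two different aryl groups enter with two different fragments (2 and 7, both from vanillin), so no statistical step is needed and the prenyl ether is present from the beginning.

Key step: step 9

Assumption: the benzylic C7' radical is taken to be held as its Cp2TiCl adduct 13 until iodine is added; a free radical oxidised directly by iodine would give the same iodide 14 and the same product.

## Route

Step 1
Reactants: 1 vanillin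
Product: 2 4-[(tert-butyldimethylsilyl)oxy]-3-methoxybenzaldehyde
Conditions: TBSCl, imidazole, CH2Cl2, 0 °C to rt
Reagents that add atoms: tert-butyldimethylsilyl chloride, CC(C)(C)[Si](C)(C)Cl
Why: Imidazole-promoted O-silylation of a phenol; the aryl silyl ether removes the acidic proton before the Grignard step and is later cleaved by fluoride.

Step 2
Reactants: 2 4-[(tert-butyldimethylsilyl)oxy]-3-methoxybenzaldehyde; 3 vinylmagnesium bromide
Product: 4 racemic 1-{4-[(tert-butyldimethylsilyl)oxy]-3-methoxyphenyl}prop-2-en-1-ol
Conditions: THF, −78 to 0 °C; then aq. NH4Cl
Reagents that add atoms: none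
Why: 1,2-Addition of a vinyl Grignard reagent to an aromatic aldehyde forms the C7–C8 bond; the carbinol centre C7 is formed racemic and is resolved in step 3.

Step 3
Reactants: 4 racemic 1-{4-[(tert-butyldimethylsilyl)oxy]-3-methoxyphenyl}prop-2-en-1-ol
Product: 5 (S)-{4-[(tert-butyldimethylsilyl)oxy]-3-methoxyphenyl}[(2R)-oxiran-2-yl]methanol (erythro)
Conditions: Ti(OiPr)4 (20 mol%), L-(+)-diisopropyl tartrate (24 mol%), tBuOOH (0.45 equiv), 4 Å MS, CH2Cl2, −20 °C; stopped below half conversion
Reagents that add atoms: tert-butyl hydroperoxide, CC(C)(C)OO
Why: Sharpless kinetic resolution of a secondary allylic alcohol: with L-(+)-tartrate the R enantiomer of 4 (the aryl counterpart of the fast-reacting S alkyl vinyl carbinols, the descriptor changing only because aryl outranks vinyl) is epoxidised faster and gives the erythro epoxy alcohol, so C7 is set by selection of one enantiomer and C8 by the catalyst. The threo epoxide from the slow enantiomer is a diastereomer and is removed by chromatography, and the unreacted S enantiomer of 4 is discarded.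

Step 4
Reactants: 1 vanillin; 6 prenyl bromide (1-bromo-3-methylbut-2-ene)
Product: 7 3-methoxy-4-[(3-methylbut-2-en-1-yl)oxy]benzaldehyde
Conditions: K2CO3, DMF, rt
Reagents that add atoms: none
Why: Williamson O-alkylation of the phenoxide with a primary allylic bromide (SN2).

Step 5
Reactants: 7 3-methoxy-4-[(3-methylbut-2-en-1-yl)oxy]benzaldehyde; 8 triethyl phosphonoacetate
Product: 9 ethyl (2E)-3-{3-methoxy-4-[(3-methylbut-2-en-1-yl)oxy]phenyl}prop-2-enoate
Conditions: NaH, THF, 0 °C to rt
Reagents that add atoms: none
Why: Horner–Wadsworth–Emmons olefination with a stabilised phosphonate anion gives the E cinnamate.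

Step 6
Reactants: 9 ethyl (2E)-3-{3-methoxy-4-[(3-methylbut-2-en-1-yl)oxy]phenyl}prop-2-enoate
Product: 10 (2E)-3-{3-methoxy-4-[(3-methylbut-2-en-1-yl)oxy]phenyl}prop-2-en-1-ol
Conditions: iBu2AlH (2.2 equiv), CH2Cl2, −78 °C; then aq. potassium sodium tartrate
Reagents that add atoms: none
Why: iBu2AlH reduces an α,β-unsaturated ester to the allylic alcohol by 1,2-hydride delivery and leaves both alkenes and the aryl ethers untouched.

Step 7
Reactants: 10 (2E)-3-{3-methoxy-4-[(3-methylbut-2-en-1-yl)oxy]phenyl}prop-2-en-1-ol
Product: 11 4-[(1E)-3-bromoprop-1-en-1-yl]-2-methoxy-1-[(3-methylbut-2-en-1-yl)oxy]benzene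
Conditions: CBr4, PPh3, CH2Cl2, 0 °C; used crude at once
Reagents that add atoms: carbon tetrabromide, BrC(Br)(Br)Br
Why: Appel bromination runs under neutral conditions without HBr, so the prenyl ether is not cleaved; the electron-rich cinnamyl bromide is labile and is used without chromatography.

Step 8
Reactants: 5 (S)-{4-[(tert-butyldimethylsilyl)oxy]-3-methoxyphenyl}[(2R)-oxiran-2-yl]methanol; 11 4-[(1E)-3-bromoprop-1-en-1-yl]-2-methoxy-1-[(3-methylbut-2-en-1-yl)oxy]benzene
Product: 12 tert-butyl(2-methoxy-4-{(S)-[(2E)-3-{3-methoxy-4-[(3-methylbut-2-en-1-yl)oxy]phenyl}prop-2-en-1-yl]oxy[(2R)-oxiran-2-yl]methyl}phenoxy)dimethylsilane (C7 arranged in space as in 16)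
Conditions: Ag2O, 4 Å MS, CH2Cl2, rt, dark
Reagents that add atoms: none
Why: Ag2O-mediated Williamson-type etherification: silver assists loss of bromide and the oxide takes up HBr, so no free alkoxide forms that could cause Payne rearrangement of the epoxy alcohol or silyl transfer. Capture at the terminal carbon keeps the styrene conjugation and gives the linear E ether, and C7 and C8 are not touched.

Step 9
Reactants: 12 tert-butyl(2-methoxy-4-{(S)-[(2E)-3-{3-methoxy-4-[(3-methylbut-2-en-1-yl)oxy]phenyl}prop-2-en-1-yl]oxy[(2R)-oxiran-2-yl]methyl}phenoxy)dimethylsilane
Product: 15 O-TBS ether of the target (7R,8S,7'R,8'S), via bis-titanium tetrahydrofuran 13 (not isolated), via benzylic iodide 14 (not isolated)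
Conditions: Cp2TiCl2, Zn dust, THF, rt (gives Cp2TiCl); solution added slowly to 12 in THF, rt; then I2, THF, rt; aq. Na2S2O3
Reagents that add atoms: none
Why: Cp2TiCl (trivalent titanium) transfers one electron to the epoxide and the C8–O bond breaks to give the secondary β-titanoxy radical at C8, the more stable of the two possible radicals, so the C9 oxygen is kept as a titanium alkoxide and the epoxide stereocentre is erased. The radical adds to the styrene carbon C8' in a 5-exo-trig closure of ring A (C8–C8' bond), preferred over 6-endo attack at C7' because only the exo mode gives a benzylic radical, and the remote prenyl alkene cannot be reached through a five- or six-membered transition state. The C7' radical is taken up by a second Cp2TiCl (13), iodine converts it into the benzylic iodide 14, and the C9 titanium alkoxide displaces iodide in a 5-exo-tet closure of ring B (C7'–O2 bond) with much SN1 character, because the prenyloxy aryl stabilises the cation. C8 is set trans to the C7 aryl because the aryl group is pseudoequatorial in the chair-like transition state (Beckwith–Houk model), and C8' is set cis to C8 by the same transition state; in addition only the cis isomer can bridge to the bicycle. C7' is set in the closure of ring B, where the aryl group takes the convex face of the forming cis-fused bicycle. The step needs epoxide opening toward C8, exo over endo cyclisation and retention at C7; these are secured by the terminal epoxide, the styrene acceptor, and the less donating silyloxy aryl at C7 together with short exposure to iodine at ambient temperature. The closest known reaction type is the Cp2TiCl-mediated epoxide opening and radical cyclisation of epoxy allyl and cinnamyl ethers with iodine-promoted closure to furofurans.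

Step 10
Reactants: 15 O-TBS ether of the target
Product: 16 4-[(7R,8S,7'R,8'S)-7'-{3-methoxy-4-[(3-methylbut-2-en-1-yl)oxy]phenyl}furofuran-7-yl]-2-methoxyphenol, the target (furo[3,4-c]furan locants 1R,3aS,4R,6aS)
Conditions: Bu4NF, THF, 0 °C; then aq. NH4Cl
Reagents that add atoms: none
Why: Fluoride cleaves the aryl silyl ether through Si–F bond formation; the conditions are not acidic, so the prenyl ether, the benzylic ethers and the four stereocentres are unaffected.

## Compound list

1 | vanillin | COc1cc(C=O)ccc1O | starting material
2 | 4-[(tert-butyldimethylsilyl)oxy]-3-methoxybenzaldehyde | COc1cc(C=O)ccc1O[Si](C)(C)C(C)(C)C | intermediate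
3 | vinylmagnesium bromide | C=C[Mg]Br | starting material
4 | racemic 1-{4-[(tert-butyldimethylsilyl)oxy]-3-methoxyphenyl}prop-2-en-1-ol | COc1cc(C(O)C=C)ccc1O[Si](C)(C)C(C)(C)C | intermediate
5 | (S)-{4-[(tert-butyldimethylsilyl)oxy]-3-methoxyphenyl}[(2R)-oxiran-2-yl]methanol | COc1cc([C@H](O)[C@H]2CO2)ccc1O[Si](C)(C)C(C)(C)C | intermediate
6 | prenyl bromide (1-bromo-3-methylbut-2-ene) | CC(C)=CCBr | starting material
7 | 3-methoxy-4-[(3-methylbut-2-en-1-yl)oxy]benzaldehyde | COc1cc(C=O)ccc1OCC=C(C)C | intermediate
8 | triethyl phosphonoacetate | CCOC(=O)CP(=O)(OCC)OCC | starting material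
9 | ethyl (2E)-3-{3-methoxy-4-[(3-methylbut-2-en-1-yl)oxy]phenyl}prop-2-enoate | CCOC(=O)/C=C/c1ccc(OCC=C(C)C)c(OC)c1 | intermediate
10 | (2E)-3-{3-methoxy-4-[(3-methylbut-2-en-1-yl)oxy]phenyl}prop-2-en-1-ol | OC/C=C/c1ccc(OCC=C(C)C)c(OC)c1 | intermediate
11 | 4-[(1E)-3-bromoprop-1-en-1-yl]-2-methoxy-1-[(3-methylbut-2-en-1-yl)oxy]benzene | BrC/C=C/c1ccc(OCC=C(C)C)c(OC)c1 | intermediate
12 | (7S,8R)-epoxy cinnamyl ether, key-step precursor (C7 arranged as in 16) | COc1cc([C@H](OC/C=C/c2ccc(OCC=C(C)C)c(OC)c2)[C@H]2CO2)ccc1O[Si](C)(C)C(C)(C)C | intermediate
13 | (7R,8S,8'S) ring A tetrahydrofuran with Cp2Ti(Cl)–O at C9 and Cp2Ti(Cl) at C7' (C7' unassigned), not isolated | COc1cc([C@@H]2OC[C@@H](C([Ti](Cl)(C3C=CC=C3)C3C=CC=C3)c3ccc(OCC=C(C)C)c(OC)c3)[C@H]2CO[Ti](Cl)(C2C=CC=C2)C2C=CC=C2)ccc1O[Si](C)(C)C(C)(C)C | intermediate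
14 | (7R,8S,8'S) ring A tetrahydrofuran C7' iodide with Cp2Ti(Cl)–O at C9 (C7' unassigned), not isolated | COc1cc([C@@H]2OC[C@@H](C(I)c3ccc(OCC=C(C)C)c(OC)c3)[C@H]2CO[Ti](Cl)(C2C=CC=C2)C2C=CC=C2)ccc1O[Si](C)(C)C(C)(C)C | intermediate
15 | O-TBS ether of the target (7R,8S,7'R,8'S) | COc1cc([C@@H]2OC[C@@H]3[C@H]2CO[C@H]3c2ccc(OCC=C(C)C)c(OC)c2)ccc1O[Si](C)(C)C(C)(C)C | intermediate
16 | (7R,8S,7'R,8'S)-furofuran with 4-hydroxy-3-methoxyphenyl at C7 and 3-methoxy-4-prenyloxyphenyl at C7' | COc1cc([C@@H]2OC[C@@H]3[C@H]2CO[C@H]3c2ccc(OCC=C(C)C)c(OC)c2)ccc1O | target

## Step count and risks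

Total steps: 10. Longest linear sequence: 7 steps (steps 4, 5, 6, 7, 8, 9, 10 from vanillin).

**Step 9 (key step).** The most likely failures are incomplete stereocontrol in the radical closure and reduction instead of oxidation of the benzylic radical. In the first case the minor C8/C8'-trans ring A cannot close ring B; in the second ring B is not formed. Iodine or hydrogen iodide may also attack the prenyl alkene and the allylic aryl ether, and acid may epimerise C7. The first two lower the yield but leave separable by-products; the attack on the prenyl group can be cured by design. Fallback: the prenyl group is taken out of the cascade and attached afterwards. Vanillin 1 would be O-allylated (allyl bromide, K2CO3) to 3-methoxy-4-(prop-2-en-1-yloxy)benzaldehyde F1. F1 would follow the sequence used for 7: olefination with 8 to the ethyl (E)-cinnamate F2, iBu2AlH reduction to the cinnamyl alcohol F3, and Appel bromination to the cinnamyl bromide F4. F4 would be joined to 5 with Ag2O to give the epoxy ether F5. The Cp2TiCl/iodine cascade on F5 would give the O-allyl O'-silyl furofuran F6, whose monosubstituted alkene is far less prone to iodine and acid. Zerovalent palladium (Pd(PPh3)4) with morpholine would remove the allyl group to give the mono-silyl diphenol F7. A Mitsunobu etherification of F7 with 3-methylbut-2-en-1-ol (PPh3, diisopropyl azodicarboxylate) would install the prenyl ether without base. The fallback sets out from 5 (with 1 and 8) and rejoins the route at 15.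

**Step 3.** The rate difference between the enantiomers of 4 may be too small, so the epoxy alcohol would carry eroded enantiomeric purity at C7. Epoxidation of the terminal alkene may also be slow, leaving time for titanium-induced decomposition of the electron-rich benzylic alcohol. Fallback: C7 is set by an enzymatic resolution, and the titanium–tartrate epoxidation is used only as a matched, full-conversion epoxidation. Racemic 4 would be acylated with vinyl acetate and immobilised Candida antarctica lipase B. By the usual rule for secondary carbinols (large aryl, medium vinyl) the enzyme acylates the R enantiomer and gives the (R)-acetate F8. After separation from the unreacted S alcohol, iBu2AlH at −78 °C would cleave the acetate without touching the aryl silyl ether and give the (R)-alcohol F9. Epoxidation of F9 with Ti(OiPr)4, L-(+)-diisopropyl tartrate and tBuOOH would give 5. The fallback sets out from 4 and rejoins at 5.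

**Step 8.** Silver-assisted ionisation of the electron-rich cinnamyl bromide may be faster than its capture by the hindered secondary alcohol, so 11 would be lost to hydrolysis, self-condensation or branched ether; the lability of 11 from step 7 adds to this. Epoxide migration in 5 is a second risk. Fallback: the O1–C9' bond is made with a robust electrophile and the aryl group is attached afterwards. 5 would be etherified with allyl bromide and Ag2O (allyl bromide does not ionise and can be used in excess) to give the allyl ether F10. A Heck reaction of F10 with 4-iodo-2-methoxy-1-[(3-methylbut-2-en-1-yl)oxy]benzene F11 would follow under ligand-free phase-transfer conditions (Pd(OAc)2, Bu4NCl, NaHCO3, DMF). F11 would come from commercial 4-iodo-2-methoxyphenol and 6 with K2CO3. Arylation at the terminal alkene carbon and β-hydride elimination toward the benzylic position would give the E cinnamyl ether. The fallback sets out from 5 and rejoins at 12, and it makes the bromide 11 unnecessary.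

## Further compounds

F1 | step 9 | 3-methoxy-4-(prop-2-en-1-yloxy)benzaldehyde | COc1cc(C=O)ccc1OCC=C
F2 | step 9 | ethyl (2E)-3-[3-methoxy-4-(prop-2-en-1-yloxy)phenyl]prop-2-enoate | CCOC(=O)/C=C/c1ccc(OCC=C)c(OC)c1
F3 | step 9 | (2E)-3-[3-methoxy-4-(prop-2-en-1-yloxy)phenyl]prop-2-en-1-ol | OC/C=C/c1ccc(OCC=C)c(OC)c1
F4 | step 9 | 4-[(1E)-3-bromoprop-1-en-1-yl]-2-methoxy-1-(prop-2-en-1-yloxy)benzene | BrC/C=C/c1ccc(OCC=C)c(OC)c1
F5 | step 9 | (7S,8R)-epoxy cinnamyl ether with allyloxy aryl in place of prenyloxy aryl | COc1cc([C@H](OC/C=C/c2ccc(OCC=C)c(OC)c2)[C@H]2CO2)ccc1O[Si](C)(C)C(C)(C)C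
F6 | step 9 | (7R,8S,7'R,8'S)-furofuran with TBS-oxy aryl at C7 and allyloxy aryl at C7' | COc1cc([C@@H]2OC[C@@H]3[C@H]2CO[C@H]3c2ccc(OCC=C)c(OC)c2)ccc1O[Si](C)(C)C(C)(C)C
F7 | step 9 | (7R,8S,7'R,8'S)-furofuran mono-TBS ether with free phenol on the C7' aryl | COc1cc([C@@H]2OC[C@@H]3[C@H]2CO[C@H]3c2ccc(O)c(OC)c2)ccc1O[Si](C)(C)C(C)(C)C
F8 | step 3 | (1R)-1-{4-[(tert-butyldimethylsilyl)oxy]-3-methoxyphenyl}prop-2-en-1-yl acetate | COc1cc([C@H](OC(C)=O)C=C)ccc1O[Si](C)(C)C(C)(C)C
F9 | step 3 | (1R)-1-{4-[(tert-butyldimethylsilyl)oxy]-3-methoxyphenyl}prop-2-en-1-ol | COc1cc([C@H](O)C=C)ccc1O[Si](C)(C)C(C)(C)C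
F10 | step 8 | tert-butyl(2-methoxy-4-{(S)-[(2R)-oxiran-2-yl](prop-2-en-1-yloxy)methyl}phenoxy)dimethylsilane | COc1cc([C@H](OCC=C)[C@H]2CO2)ccc1O[Si](C)(C)C(C)(C)C
F11 | step 8 | 4-iodo-2-methoxy-1-[(3-methylbut-2-en-1-yl)oxy]benzene | COc1cc(I)ccc1OCC=C(C)C
A1 | alternative 1 | trans-3,4-disubstituted 5-menthyloxy lactone, C7 carbinol epimers | O=C1O[C@H](O[C@H]2C[C@@H](C)CC[C@@H]2C(C)C)[C@@H](C2(c3ccc(OCC=C(C)C)c(OC)c3)SCCCS2)[C@@H]1C(O)c1ccc(O[Si](C)(C)C(C)(C)C)c(OC)c1
A2 | alternative 1 | 5-menthyloxy-2(5H)-furanone (configuration as in the SMILES) | O=C1O[C@H](O[C@H]2C[C@@H](C)CC[C@@H]2C(C)C)C=C1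
A3 | alternative 1 | 2-{3-methoxy-4-[(3-methylbut-2-en-1-yl)oxy]phenyl}-1,3-dithiane | COc1cc(C2SCCCS2)ccc1OCC=C(C)C
A4 | alternative 2 | bis-TBS ether of the C2-symmetric (7R,8S,7'R,8'S) diphenol | COc1cc([C@@H]2OC[C@@H]3[C@H]2CO[C@H]3c2ccc(O[Si](C)(C)C(C)(C)C)c(OC)c2)ccc1O[Si](C)(C)C(C)(C)C
A5 | alternative 2 | cis-fused 3,7-dioxabicyclo[3.3.0]octane-2,6-diyl diacetate (anomeric centres unassigned) | CC(=O)OC1OC[C@@H]2[C@H]1COC2OC(C)=O
A6 | alternative 2 | {4-[(tert-butyldimethylsilyl)oxy]-3-methoxyphenyl}zinc bromide | COc1cc([Zn]Br)ccc1O[Si](C)(C)C(C)(C)C
A7 | alternative 2 | C2-symmetric (7R,8S,7'R,8'S) diphenol | COc1cc([C@@H]2OC[C@@H]3[C@H]2CO[C@H]3c2ccc(O)c(OC)c2)ccc1O
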